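**Retrosynthetic overview**
- C–C disconnection of the 1,3-diketone by crossed Claisen condensation: a 2,4-dioxygenated 5-prenylacetophenone enolate plus a methyl 4-oxy-3-prenylbenzoate.
- Each prenyl group is disconnected to an aryl halide and prenyl-Bpin (linear-selective Suzuki–Miyaura coupling).
- All three phenols are carried as MOM ethers and released together in the last step under aprotic conditions.
- No rings are formed; both benzene rings are purchased with the correct oxygenation and halogen pattern.

**Assumptions**
- The target has no stereocentres and its alkenes have no E/Z isomerism, so it is achiral and "single enantiomer" does not apply; it is drawn as the diketo tautomer.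
- Compound 1 is taken as a catalogue building block (not checked); if unavailable it is one step from 4-bromoresorcinol (AcOH, BF3·OEt2).

**Route**

Step 1
Reactants: 1, 1-(5-bromo-2,4-dihydroxyphenyl)ethan-1-one; 2, chloromethyl methyl ether (MOMCl)
Product: 3, 1-[5-bromo-2,4-bis(methoxymethoxy)phenyl]ethan-1-one
Conditions: NaH (2.3 equiv), DMF, 0 °C; MOMCl (2.6 equiv), 0 °C → rt
Reagents that add atoms: MOMCl, COCCl
Why: O-alkylation of both phenoxides (Williamson-type acetal formation); NaH is used because the hydrogen-bonded 2-OH is sluggish with amine bases, and the phenols are far more acidic than the methyl ketone.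

Step 2
Reactants: 3; 4, prenylboronic acid pinacol ester (4,4,5,5-tetramethyl-2-(3-methylbut-2-en-1-yl)-1,3,2-dioxaborolane)
Product: 5, 1-[2,4-bis(methoxymethoxy)-5-(3-methylbut-2-en-1-yl)phenyl]ethan-1-one
Conditions: 4 (1.5 equiv), Pd(dppf)Cl2·CH2Cl2 (10 mol%), CsF (4 equiv), THF, reflux
Reagents that add atoms: prenyl-Bpin, CC(C)=CCB1OC(C)(C)C(C)(C)O1
Why: Suzuki–Miyaura allyl coupling; the allyl-Pd intermediate equilibrates and reductively eliminates at the unhindered CH2 terminus to give the linear prenyl arene, and anhydrous fluoride activation leaves the ketone and MOM ethers untouched.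

Step 3
Reactants: 6, methyl 4-hydroxy-3-iodobenzoate; 2, MOMCl
Product: 7, methyl 3-iodo-4-(methoxymethoxy)benzoate
Conditions: MOMCl (1.5 equiv), i-Pr2NEt (2 equiv), CH2Cl2, 0 °C → rt
Reagents that add atoms: MOMCl, COCCl
Why: Standard phenol MOM protection; it removes the acidic OH that would turn the ester into an unreactive phenoxide-benzoate in the Claisen step.

Step 4
Reactants: 7; 4, prenylboronic acid pinacol ester
Product: 8, methyl 4-(methoxymethoxy)-3-(3-methylbut-2-en-1-yl)benzoate
Conditions: 4 (1.5 equiv), Pd(dppf)Cl2·CH2Cl2 (5 mol%), CsF (4 equiv), THF, reflux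
Reagents that add atoms: prenyl-Bpin, CC(C)=CCB1OC(C)(C)C(C)(C)O1
Why: Same linear-selective Suzuki–Miyaura prenylation on the more reactive aryl iodide; the non-hydrolytic CsF/THF conditions preserve the methyl ester.

Step 5
Reactants: 5; 8
Product: 9, 1-[2,4-bis(methoxymethoxy)-5-(3-methylbut-2-en-1-yl)phenyl]-3-[4-(methoxymethoxy)-3-(3-methylbut-2-en-1-yl)phenyl]propane-1,3-dione
Conditions: NaH (3 equiv), 8 (1.2 equiv), THF, reflux, slow addition of 5; quench AcOH / aq NH4Cl
Reagents that add atoms: none (only 5 and 8; MeOH is lost)
Why: Crossed Claisen condensation of the methyl ketone enolate with the non-enolisable aryl ester, driven by irreversible deprotonation of the product β-diketone; MOM ethers and prenyl groups are inert to NaH.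

Step 6
Reactants: 9
Product: 10, Glycyrdione A, 1-[2,4-dihydroxy-5-(3-methylbut-2-en-1-yl)phenyl]-3-[4-hydroxy-3-(3-methylbut-2-en-1-yl)phenyl]propane-1,3-dione
Conditions: TMSOTf (8 equiv), 2,2′-bipyridyl (12 equiv), MeCN, 0 °C → rt; then H2O, rt
Reagents that add atoms: none
Why: Silyl-triflate/bipyridyl cleavage of aryl MOM ethers gives aryl TMS ethers (and the TMS enol ether of the diketone) without Brønsted acid, and water then releases the phenols. This avoids the two acid-driven side reactions: cyclodehydration of the 2-hydroxy-1,3-diketone to the flavone and cyclisation of the o-prenylphenols to chromans.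

**Compound list**
1 | 1-(5-bromo-2,4-dihydroxyphenyl)ethan-1-one | CC(=O)c1cc(Br)c(O)cc1O | starting material
2 | chloromethyl methyl ether (MOMCl) | COCCl | starting material (reagent)
3 | 1-[5-bromo-2,4-bis(methoxymethoxy)phenyl]ethan-1-one | CC(=O)c1cc(Br)c(OCOC)cc1OCOC | intermediate
4 | prenylboronic acid pinacol ester | CC(C)=CCB1OC(C)(C)C(C)(C)O1 | starting material (reagent)
5 | 1-[2,4-bis(methoxymethoxy)-5-(3-methylbut-2-en-1-yl)phenyl]ethan-1-one | CC(=O)c1cc(CC=C(C)C)c(OCOC)cc1OCOC | intermediate
6 | methyl 4-hydroxy-3-iodobenzoate | COC(=O)c1ccc(O)c(I)c1 | starting material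
7 | methyl 3-iodo-4-(methoxymethoxy)benzoate | COC(=O)c1ccc(OCOC)c(I)c1 | intermediate
8 | methyl 4-(methoxymethoxy)-3-(3-methylbut-2-en-1-yl)benzoate | COC(=O)c1ccc(OCOC)c(CC=C(C)C)c1 | intermediate
9 | tris-MOM diketone (name in Step 5) | CC(C)=CCc1cc(C(=O)CC(=O)c2cc(CC=C(C)C)c(OCOC)cc2OCOC)ccc1OCOC | intermediate
10 | Glycyrdione A | CC(C)=CCc1cc(C(=O)CC(=O)c2cc(CC=C(C)C)c(O)cc2O)ccc1O | target

**Step count**
Total steps: 6. Longest linear sequence: 4 (steps 1 → 2 → 5 → 6, or 3 → 4 → 5 → 6).

**Three steps most likely to fail**
1. Step 6, global MOM removal. Risk: flavone formation by cyclodehydration, chroman formation, or MOM transfer to the diketone carbon. Fallback: switch to fluoride-labile protection. Remove the MOM groups at the fragment stage (before any diketone exists) and re-protect as TBS ethers, leaving the 2-OH free. Join the fragments by LiHMDS polyanion C-acylation with 4-(TBSO)-3-prenylbenzoyl chloride, and finish with TBAF/AcOH.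
2. Step 5, crossed Claisen. Risk: the electron-rich, poorly electrophilic ester reacts slowly and the ketone self-condenses. Fallback: Baker–Venkataraman route. Protect only the 4-OH of the ketone, O-acylate the free 2-OH with the acid from saponified 8 (EDC/DMAP), then induce intramolecular O→C acyl transfer with KOH/pyridine or LiHMDS.
3. Step 2, Suzuki prenylation of the electron-rich aryl bromide (step 4 shares the regiochemistry risk). Risk: slow oxidative addition and some branched "reverse-prenyl" product. Fallback: replace the boron/Pd coupling with stoichiometric π-prenylnickel bromide dimer (from prenyl bromide and Ni(cod)2) in DMF at about 60 °C. This couples aryl bromides at the primary allyl terminus and tolerates ketones.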